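**Strategy.** Everything rests on cutting the O1–C8a bond of the pyran (ring C). Without it, ring A is a 3,4,5-trimethoxybenzyl group whose two C–H positions next to C4a are equivalent and each para to a methoxy group, so no halogen handle is needed. The key step, also the last step, is a dehydrogenative C–H/O–H coupling: a hypervalent iodine oxidant converts ring A into its radical cation and the hydroxyl on C2 closes ring C. The precursor is an open-chain (S)-2-quinonyl-3-arylpropan-1-ol. Its ring B already stands at the quinone level and cannot be oxidised. C3 is set earlier by an Evans alkylation, and ring B derives from symmetric pentamethoxybenzene.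

Key step: step 6

Assumption: pentamethoxybenzene is taken as a catalogue compound, and atoms are numbered as in an isoflavan (O1, C2, C3, C4, C4a, C5 to C8, C8a for rings C and A; C1' to C6' for ring B).

**Step 1**
Reactants: 1 (S)-4-benzyloxazolidin-2-one; 2 bromoacetyl bromide
Product: 4 (S)-4-benzyl-3-(bromoacetyl)oxazolidin-2-one, via N-lithio oxazolidinone 3 (not isolated)
Conditions: n-BuLi (1.0 equiv), THF, −78 °C; then 2, −78 °C to 0 °C
Reagents that add atoms: none
Why: N-acylation of the lithiated oxazolidinone by the acid bromide is faster at low temperature than displacement at the CH2Br carbon, which is the standard loading of an oxazolidinone auxiliary and does not involve its stereocentre.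

**Step 2**
Reactants: 5 pentamethoxybenzene; 4 (S)-4-benzyl-3-(bromoacetyl)oxazolidin-2-one
Product: 8 (S)-4-benzyl-3-[2-(2,3,4,5,6-pentamethoxyphenyl)acetyl]oxazolidin-2-one, via pentamethoxyphenyllithium 6 (not isolated), via pentamethoxyphenylzinc chloride 7 (not isolated)
Conditions: 5, n-BuLi, THF, 0 °C to rt; ZnCl2, 0 °C; then 4, Pd2(dba)3 (cat.), SPhos (cat.), THF, rt
Reagents that add atoms: none
Why: The only ring C–H of 5 lies between two methoxy groups, so directed ortho-lithiation is unambiguous, and after transmetalation a Negishi coupling of the arylzinc chloride with the α-bromo carbonyl compound (oxidative addition to zerovalent palladium gives a palladium enolate, reductive elimination forms the aryl–CH2 bond) should give the arylacetyl imide with the auxiliary untouched.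

**Step 3**
Reactants: 8 (S)-4-benzyl-3-[2-(2,3,4,5,6-pentamethoxyphenyl)acetyl]oxazolidin-2-one; 9 3,4,5-trimethoxybenzyl bromide
Product: 11 (S)-4-benzyl-3-[(S)-2-(2,3,4,5,6-pentamethoxyphenyl)-3-(3,4,5-trimethoxyphenyl)propanoyl]oxazolidin-2-one, via sodium Z-enolate 10 (not isolated)
Conditions: NaN(SiMe3)2, THF, −78 °C; then 9, −78 °C to −20 °C
Reagents that add atoms: none
Why: In this Evans asymmetric alkylation the chelated Z-enolate is shielded on one face by the benzyl group of the (S)-auxiliary, so the benzylic bromide should enter from the other face and set the future C3 as (S), and any minor diastereomer can be removed by chromatography or crystallisation.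

**Step 4**
Reactants: 11 (S)-4-benzyl-3-[(S)-2-(2,3,4,5,6-pentamethoxyphenyl)-3-(3,4,5-trimethoxyphenyl)propanoyl]oxazolidin-2-one
Product: 12 (S)-2-(2,3,4,5,6-pentamethoxyphenyl)-3-(3,4,5-trimethoxyphenyl)propan-1-ol
Conditions: LiBH4, H2O (1 equiv), Et2O–THF, 0 °C; aqueous work-up
Reagents that add atoms: none
Why: Reductive cleavage of the N-acyloxazolidinone with LiBH4 attacks the exocyclic carbonyl, is too weakly basic to epimerise the α-aryl stereocentre, and returns the auxiliary.

**Step 5**
Reactants: 12 (S)-2-(2,3,4,5,6-pentamethoxyphenyl)-3-(3,4,5-trimethoxyphenyl)propan-1-ol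
Product: 13 2-[(S)-1-hydroxy-3-(3,4,5-trimethoxyphenyl)propan-2-yl]-3,5,6-trimethoxy-1,4-benzoquinone
Conditions: (NH4)2Ce(NO3)6 (2.2 equiv), MeCN–H2O, 0 °C
Reagents that add atoms: water, O
Why: In this oxidative demethylation of a para-dimethoxyarene, ring B is the more electron-rich ring and the only one with para pairs of methoxy groups, its two pairs (C2'/C5' and C3'/C6') are mirror-related so only one quinone can form, and any capture of the ring B radical cation by the side-chain hydroxyl should end in the same quinone after hydrolysis.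

**Step 6**
Reactants: 13 2-[(S)-1-hydroxy-3-(3,4,5-trimethoxyphenyl)propan-2-yl]-3,5,6-trimethoxy-1,4-benzoquinone
Product: 14 (S)-2,3,5-trimethoxy-6-(6,7,8-trimethoxychroman-3-yl)-1,4-benzoquinone
Conditions: PhI(OCOCF3)2 (1.1 equiv, slow addition), (CF3)2CHOH, 0.01 M, 0 °C
Reagents that add atoms: none
Why: PhI(OCOCF3)2 in (CF3)2CHOH takes one electron from the only electron-rich π system left, ring A, the C2 hydroxyl adds to the radical cation at the ring carbon next to C4a and para to a methoxy group (the future C8a), and a second electron transfer with loss of the ring proton restores aromaticity. The closest known reaction type is the hypervalent-iodine-mediated dehydrogenative cyclisation of 3-(alkoxyaryl)propan-1-ols to chromans through arene radical cations. Ring C closes by O1–C8a bond formation through a six-membered transition state (formally 6-exo-trig on the C8a=C8 Kekulé bond), whereas contact of the hydroxyl with ring B would be a disfavoured 5-endo addition at C6' or a reversible hemiketal at C2'. No new stereocentre is formed, and C3 from step 3 is not touched because the acidic, base-free medium does not trigger the quinone/quinone-methide tautomerism that could scramble it. Site selectivity comes from local symmetry, since the two C–H positions flanking C4a are interchanged by rotation about C4–C4a and only one chroman can form, and ring selectivity comes from the quinone level of ring B. Over-oxidation of the more electron-rich product is held back by near-stoichiometric oxidant, high dilution and the absence of water.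

**Compound list**
1 | (S)-4-benzyloxazolidin-2-one | O=C1OC[C@H](Cc2ccccc2)N1 | starting material
2 | bromoacetyl bromide | BrCC(=O)Br | starting material
3 | N-lithio (S)-4-benzyloxazolidin-2-one | [Li]N1[C@@H](Cc2ccccc2)COC1=O | intermediate
4 | (S)-4-benzyl-3-(bromoacetyl)oxazolidin-2-one | BrCC(=O)N1[C@@H](Cc2ccccc2)COC1=O | intermediate
5 | pentamethoxybenzene | COc1cc(OC)c(OC)c(OC)c1OC | starting material
6 | pentamethoxyphenyllithium | [Li]c1c(OC)c(OC)c(OC)c(OC)c1OC | intermediate
7 | pentamethoxyphenylzinc chloride | Cl[Zn]c1c(OC)c(OC)c(OC)c(OC)c1OC | intermediate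
8 | (S)-4-benzyl-3-[2-(2,3,4,5,6-pentamethoxyphenyl)acetyl]oxazolidin-2-one | COc1c(OC)c(OC)c(OC)c(OC)c1CC(=O)N1[C@@H](Cc2ccccc2)COC1=O | intermediate
9 | 3,4,5-trimethoxybenzyl bromide | COc1cc(CBr)cc(OC)c1OC | starting material
10 | sodium Z-enolate of 8 | [Na+].[O-]/C(=C\c1c(OC)c(OC)c(OC)c(OC)c1OC)N1[C@@H](Cc2ccccc2)COC1=O | intermediate
11 | (S)-4-benzyl-3-[(S)-2-(2,3,4,5,6-pentamethoxyphenyl)-3-(3,4,5-trimethoxyphenyl)propanoyl]oxazolidin-2-one | COc1c(OC)c(OC)c(OC)c(OC)c1[C@@H](C(=O)N1[C@@H](Cc2ccccc2)COC1=O)Cc1cc(OC)c(OC)c(OC)c1 | intermediate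
12 | (S)-2-(2,3,4,5,6-pentamethoxyphenyl)-3-(3,4,5-trimethoxyphenyl)propan-1-ol | COc1c(OC)c(OC)c(OC)c(OC)c1[C@@H](CO)Cc1cc(OC)c(OC)c(OC)c1 | intermediate
13 | 2-[(S)-1-hydroxy-3-(3,4,5-trimethoxyphenyl)propan-2-yl]-3,5,6-trimethoxy-1,4-benzoquinone | COC1=C(OC)C(=O)C([C@@H](CO)Cc2cc(OC)c(OC)c(OC)c2)=C(OC)C1=O | intermediate
14 | (S)-2,3,5-trimethoxy-6-(6,7,8-trimethoxychroman-3-yl)-1,4-benzoquinone | COC1=C(OC)C(=O)C([C@H]2COc3c(cc(OC)c(OC)c3OC)C2)=C(OC)C1=O | target

**Total step count:** 6. **Longest linear sequence:** 6 steps (1 → 4 → 8 → 11 → 12 → 13 → 14).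

**Steps most likely to fail**

Step 6. The closed product is more electron-rich than its precursor. Further oxidation or oxidative dimerisation at C5 may therefore outrun ring closure, or the radical cation may lose a benzylic proton at C4 before the hydroxyl arrives. The fallback makes the C–O bond by cross-coupling instead of by oxidation and unmasks the quinone afterwards. It sets out from 12. N-Bromosuccinimide in MeCN at 0 °C can only brominate ring A, because ring B has no C–H, and should give (S)-3-(2-bromo-3,4,5-trimethoxyphenyl)-2-(2,3,4,5,6-pentamethoxyphenyl)propan-1-ol F1. An intramolecular Buchwald–Hartwig etherification (Pd(OAc)2, 2-(di-tert-butylphosphino)-1,1'-binaphthyl, Cs2CO3, toluene, 80 °C) then closes ring C to (S)-6,7,8-trimethoxy-3-(2,3,4,5,6-pentamethoxyphenyl)chroman F2. Finally (NH4)2Ce(NO3)6 in aqueous MeCN at 0 °C should oxidise ring B, the more electron-rich ring, and the route is rejoined at 14.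

Step 2. Transmetalation of the arylzinc with two ortho substituents may be slow. Reduction of the bromo imide or protonation of the organozinc could then compete with coupling. The fallback builds the arylacetic acid first and attaches the auxiliary by acylation. It sets out from 5. Lithiation to 6 and opening of ethylene oxide (THF, 0 °C) should give 2-(2,3,4,5,6-pentamethoxyphenyl)ethanol F3. TEMPO (cat.) with PhI(OAc)2 in MeCN–H2O oxidises it to (2,3,4,5,6-pentamethoxyphenyl)acetic acid F4. Pivaloyl chloride and Et3N (THF, −20 °C) give (2,3,4,5,6-pentamethoxyphenyl)acetic pivalic anhydride F5, which acylates 3, made from 1 as in step 1. The route is rejoined at 8.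

Step 5. The oxidant may also attack ring A or its benzylic position, and trapping of the ring B radical cation by the free hydroxyl may slow clean quinone formation. The fallback replaces the chemical oxidant by an anodic ketalisation followed by hydrolysis. It sets out from 12. Anodic oxidation at a Pt anode in methanolic KOH (undivided cell, 0 °C) should add two methoxy groups across C2'/C5' of the more easily oxidised ring B. This gives (S)-2-(2,3,3,4,5,6,6-heptamethoxycyclohexa-1,4-dien-1-yl)-3-(3,4,5-trimethoxyphenyl)propan-1-ol F6. Mild hydrolysis (aqueous AcOH, rt) releases both carbonyl groups, and the route is rejoined at 13.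

**Further compounds**
F1 | step 6 | (S)-3-(2-bromo-3,4,5-trimethoxyphenyl)-2-(2,3,4,5,6-pentamethoxyphenyl)propan-1-ol | COc1c(OC)c(OC)c(OC)c(OC)c1[C@@H](CO)Cc1cc(OC)c(OC)c(OC)c1Br
F2 | step 6 | (S)-6,7,8-trimethoxy-3-(2,3,4,5,6-pentamethoxyphenyl)chroman | COc1c(OC)c(OC)c(OC)c(OC)c1[C@H]1COc2c(cc(OC)c(OC)c2OC)C1
F3 | step 2 | 2-(2,3,4,5,6-pentamethoxyphenyl)ethanol | COc1c(OC)c(OC)c(OC)c(OC)c1CCO
F4 | step 2 | (2,3,4,5,6-pentamethoxyphenyl)acetic acid | COc1c(OC)c(OC)c(OC)c(OC)c1CC(=O)O
F5 | step 2 | (2,3,4,5,6-pentamethoxyphenyl)acetic pivalic anhydride | COc1c(OC)c(OC)c(OC)c(OC)c1CC(=O)OC(=O)C(C)(C)C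
F6 | step 5 | (S)-2-(2,3,3,4,5,6,6-heptamethoxycyclohexa-1,4-dien-1-yl)-3-(3,4,5-trimethoxyphenyl)propan-1-ol | COC1=C(OC)C(OC)(OC)C([C@@H](CO)Cc2cc(OC)c(OC)c(OC)c2)=C(OC)C1(OC)OC
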